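The substrate left at one moment cannot say by itself which way the rest went, but two charges read at the same moment can.

| flask | substrate | remark | time |
|---|---|---|---|
| ochre | 0.50 mM | run made earlier |  |
| amber | 2 mM | run made earlier |  |
| flask | 1.0 mM |  | 6.0 min |

| run | time / min | target / % | substrate / % |
|---|---|---|---|
| ochre | 0.417 | 16.9 | 37.7 |
| ochre | 0.667 | 26.1 | 22.8 |
| ochre | 0.833 | 29.4 | 17.4 |
| ochre | 1.33 | 34.0 | 7.0 |
| ochre | 2.00 | 33.7 | 2.6 |
| ochre | 3.00 | 31.8 | 0.4 |
| ochre | 5.00 | 29.6 | 0.1 |
| amber | 0.417 | 12.3 | 20.2 |
| amber | 0.667 | 17.3 | 10.9 |
| amber | 0.833 | 18.9 | 8.1 |
| amber | 1.33 | 20.7 | 2.6 |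
| amber | 2.00 | 20.7 | 0.6 |
| amber | 3.00 | 19.5 | 0.1 |
| amber | 5.00 | 18.4 | 0.7 |

(readings scatter by 0.5 percentage points)

- percentages count the substrate that a species holds: one self-condensation product counts as two
- steps under discussion: intermediate <-> isomer of the product A; intermediate <-> target; 2 substrate -> self-condensation product; target <-> isomer of the product B; substrate -> intermediate

* the moment within 6.0 min at which there is most target
* the amount of target, in percent of the substrate charged, at that time
* the first time at which target reaches 20%, in the same percent, in min

We work with the inverse of the fraction left. If substrate goes by a first-order step and by self-condensation, that inverse equals E plus a times (E less one). Here E is the growth of the inverse by the first-order step taken by itself, and a, proportional to the charge, is the selectivity factor: self-condensation rate over first-order rate at the start.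

At 0.417 min, the ochre and amber inverses differ by 2.30. Their charges stand at 4.00 to one, so these readings give ochre a times (E less one) = 0.766, E = 1.89, a = 0.864, and scaling by the charge we estimate a = 1.73 for our flask.

Integrating the fraction left gives the escape share, the part of the charge passing through the first-order step: the logarithm of (one plus a), divided by a. It is 0.721 for ochre, 0.432 for amber and 0.581 for the flask.

The highest readings divided by these shares give 47.2% and 47.9%, close together. With their mean 47.5%, we estimate the flask peak at 27.6%.

The weak link is a, taken at one moment. Read again at 0.667 min, ochre's a is 0.892, and our estimate of the flask peak comes to 27.6%.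

The forecast gives 27.7% (26.5% to 28.8%) at 1.6 min, and the asked level at 0.58 min, with a for the flask at 1.55 against our 1.73. Its ground: “Substrate loss is faster than first order and speeds up with concentration”.

The flask reaches the asked level at 0.575 min and peaks at 28.2% at 1.52 min.

    intermediate ⇌ isomer of the product A (K = 2.10, k = 0.00500 s⁻¹)
    intermediate ⇌ target (K = 3.10, k = 0.0580 s⁻¹)
    2 substrate → self-condensation product (k = 21.0 L mol⁻¹ s⁻¹)
    target ⇌ isomer of the product B (K = 0.700, k = 0.00900 s⁻¹)
    substrate → intermediate (k = 0.0260 s⁻¹)

Self-condensation product holds 40.5% of the flask's charge at 6.00 min, against the 41.9% that the escape share leaves to it. A neighbour charged with 0.40 mM has a = 0.691 and an escape share of 0.760, so the mean peak per escaped charge gives 36.1%; that neighbour's peak is 36.2%.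

The earlier runs and the new flask were computed on assumed constants; scatter was added.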